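**Strategy.** Ring A (C1 quaternary, C2=O, C3, C4–OH, C5, C6–O) is traced back to a pentasubstituted phloroglucinol whose C1 is made quaternary last by a chirality-transferring dearomative Claisen rearrangement. The benzene ring itself is built by ring expansion: a Danheiser benzannulation inserts the two carbons of a lavandulyl siloxyalkyne (C1, C6) into a 3-ethoxycyclobutenone (C2, C5, C4, C3) through a 4π-opening/[2+2]/4π-opening/6π-closure cascade, and fluoride then closes a δ-lactone. The step exploits the alternating oxygens on C2, C4 and C6 of ring A (ketene carbonyl, enol ether, ynol ether) and places lavandulyl, phenylpropanoate and the lone ring hydrogen regiospecifically from a precursor that contains no six-membered carbocycle.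

Key step: step 9

Locants used below: ring A carbons C1–C6 as in the overview; pyranone ring O1′, C2′, C3′, C4′(=O); "lavandulyl" means (2R)-5-methyl-2-(prop-1-en-2-yl)hex-4-en-1-yl.
Assumption: the alkaloid-controlled steps 6 and 11 are taken to give the (S)-hemiester with quinidine and the (2′R)-chromanone with quinine; if either sense is the opposite, the pseudo-enantiomeric alkaloid is used instead.
Remark: a metal salt made by simple deprotonation of a numbered compound just before the next reagent is added is treated as that compound and carries no number of its own.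

Step 1
Reactants: 1 (4S)-4-benzyl-1,3-oxazolidin-2-one; 2 3-methylbut-2-enoyl chloride
Product: 3 (4S)-4-benzyl-3-(3-methylbut-2-enoyl)-1,3-oxazolidin-2-one
Conditions: n-BuLi, THF, −78 °C; then 2, −78 → 0 °C
Reagents that add atoms: none
Why: N-acylation of the lithiated Evans auxiliary by the acid chloride (imide formation); no stereocentre is formed.

Step 2
Reactants: 3 (4S)-4-benzyl-3-(3-methylbut-2-enoyl)-1,3-oxazolidin-2-one; 4 1-bromo-3-methylbut-2-ene
Product: 5 (4S)-4-benzyl-3-[(2S)-5-methyl-2-(prop-1-en-2-yl)hex-4-enoyl]-1,3-oxazolidin-2-one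
Conditions: NaN(SiMe3)2, THF, −78 °C; then 4, −78 → −40 °C
Reagents that add atoms: none
Why: Deconjugative Evans alkylation: γ-deprotonation gives the chelated Z-dienolate, which should be alkylated at Cα on the face opposite the benzyl group, so the auxiliary sets the lavandulyl stereocentre.

Step 3
Reactants: 5 (4S)-4-benzyl-3-[(2S)-5-methyl-2-(prop-1-en-2-yl)hex-4-enoyl]-1,3-oxazolidin-2-one
Product: 6 (2S)-5-methyl-2-(prop-1-en-2-yl)hex-4-en-1-ol ((S)-lavandulol)
Conditions: LiBH4, H2O (1 equiv), Et2O, 0 °C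
Reagents that add atoms: none
Why: Reductive cleavage of the N-acyl oxazolidinone by hydride should give the primary alcohol without touching the stereocentre and return the auxiliary.

Step 4
Reactants: 6 (2S)-5-methyl-2-(prop-1-en-2-yl)hex-4-en-1-ol; 7 ethyne
Product: 9 (4R)-7-methyl-4-(prop-1-en-2-yl)oct-6-en-1-yne, via lavandulyl triflate 8 (not isolated)
Conditions: Tf2O, 2,6-lutidine, CH2Cl2, −78 °C; then LiC≡CH (from 7 and n-BuLi, THF, −78 °C), DMPU, −78 → −20 °C
Reagents that add atoms: none
Why: Triflation followed by SN2 alkylation of lithium acetylide at low temperature, where substitution at the β-branched primary carbon should outrun E2 loss of the allylic β-hydrogen; the stereocentre is untouched and only its CIP descriptor changes.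

Step 5
Reactants: 9 (4R)-7-methyl-4-(prop-1-en-2-yl)oct-6-en-1-yne
Product: 11 {[(4R)-7-methyl-4-(prop-1-en-2-yl)oct-6-en-1-yn-1-yl]oxy}tri(propan-2-yl)silane, via lithium ynolate 10 (not isolated)
Conditions: n-BuLi, THF, −78 °C; LiOOt-Bu (from t-BuOOH and LiN(SiMe3)2), −78 → 0 °C; then i-Pr3SiOTf, −78 °C
Reagents that add atoms: lithium tert-butyl peroxide CC(C)(C)OO[Li]; triisopropylsilyl trifluoromethanesulfonate CC(C)[Si](C(C)C)(C(C)C)OS(=O)(=O)C(F)(F)F
Why: Oxidation of the lithium acetylide by the lithium peroxide gives the ynolate, whose O-silylation (siloxyalkyne synthesis) should give a thermally robust ynol silyl ether.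

Step 6
Reactants: 12 4-phenyloxane-2,6-dione (3-phenylglutaric anhydride)
Product: 13 (3S)-5-methoxy-5-oxo-3-phenylpentanoic acid
Conditions: MeOH (3 equiv), quinidine (1.1 equiv), toluene, −55 °C
Reagents that add atoms: methanol CO
Why: Cinchona-alkaloid-mediated desymmetrising methanolysis of the prochiral anhydride: the alkaloid directs methanol to one enantiotopic carbonyl and so sets the benzylic stereocentre by reagent control.

Step 7
Reactants: 13 (3S)-5-methoxy-5-oxo-3-phenylpentanoic acid
Product: 14 methyl (3R)-5-chloro-5-oxo-3-phenylpentanoate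
Conditions: (COCl)2, DMF (cat.), CH2Cl2, 0 → 23 °C
Reagents that add atoms: oxalyl chloride O=C(Cl)C(Cl)=O
Why: Acid chloride formation through the chloroiminium catalyst; the β-stereocentre cannot enolise and only its CIP descriptor changes.

Step 8
Reactants: 14 methyl (3R)-5-chloro-5-oxo-3-phenylpentanoate; 15 ethoxyethyne
Product: 17 methyl (3R)-3-(2-ethoxy-4-oxocyclobut-2-en-1-yl)-3-phenylpropanoate (both epimers at the ring CH), via ketene 16 (not isolated)
Conditions: Et3N, 15 (3 equiv), Et2O, slow addition of 14, 0 → 23 °C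
Reagents that add atoms: none
Why: Dehydrochlorination gives the aldoketene, which should undergo regioselective thermal [2+2] cycloaddition with the ynol ether (ketene carbonyl carbon to the unsubstituted alkyne carbon); the new ring CH forms as a mixture, which does not matter because it becomes an aromatic carbon.

Step 9
Reactants: 17 methyl (3R)-3-(2-ethoxy-4-oxocyclobut-2-en-1-yl)-3-phenylpropanoate; 11 {[(4R)-7-methyl-4-(prop-1-en-2-yl)oct-6-en-1-yn-1-yl]oxy}tri(propan-2-yl)silane
Product: 24 (4S)-5-ethoxy-7-hydroxy-8-lavandulyl-4-phenyl-3,4-dihydro-2H-chromen-2-one, via vinylketene 18 (not isolated), via cyclobutenone adduct 19 (not isolated), via dienylketene 20 (not isolated), via cyclohexadienone 21 (not isolated), via silyl ether phenol 22 (not isolated), via diphenol ester 23 (not isolated)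
Conditions: 11 (1.3 equiv), toluene, 110 °C; then Bu4NF, THF, 0 → 23 °C; aq. NH4Cl
Reagents that add atoms: none
Why: Danheiser benzannulation: thermal 4π-electrocyclic opening of 17 gives vinylketene 18, which adds across the siloxyalkyne ([2+2], ketene carbon to the lavandulyl-bearing β-carbon of the ynol ether) to give the four-membered ketone 19, whose 4π opening to dienylketene 20 and 6π closure (C2–C3 bond) expand the four-membered ring by the two alkyne carbons to cyclohexadienone 21, which tautomerises to phenol 22. The carbocycle is thus closed by a disrotatory 6π electrocyclisation, and the δ-lactone by 6-exo-trig acyl substitution of the C2 phenoxide on the side-chain ester once Bu4NF has removed the silyl group. No stereocentre is created: the lavandulyl and benzylic centres are spectators and the ring CH of 17 becomes aromatic. The step needs regiocontrol in the ketene–alkyne cycloaddition, which the polarisation of the ynol ether secures, so that lavandulyl ends on C1 between the C2 and C6 oxygens, the phenylpropanoate on C3 and the only ring hydrogen on C5. It also needs the ketene to prefer the alkyne over the lavandulyl alkenes, which the far higher ketenophilicity of the siloxyalkyne used in excess should secure.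

Step 10
Reactants: 24 (4S)-5-ethoxy-7-hydroxy-8-lavandulyl-4-phenyl-3,4-dihydro-2H-chromen-2-one; 25 (2E)-2-methylbut-2-enoyl chloride (tigloyl chloride)
Product: 26 (4S)-5-ethoxy-7-hydroxy-6-[(2E)-2-methylbut-2-enoyl]-8-lavandulyl-4-phenyl-3,4-dihydro-2H-chromen-2-one
Conditions: EtMgBr (1.0 equiv), Et2O/toluene, 0 °C; then 25, 23 °C
Reagents that add atoms: none
Why: Magnesium-phenolate-directed ortho C-acylation in a non-coordinating solvent should deliver the acyl chloride to the only free ortho position (C5) without any Lewis or Brønsted acid that would attack the lavandulyl alkenes.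

Step 11
Reactants: 26 (4S)-5-ethoxy-7-hydroxy-6-[(2E)-2-methylbut-2-enoyl]-8-lavandulyl-4-phenyl-3,4-dihydro-2H-chromen-2-one
Product: 27 (2R,6S)-5-ethoxy-2,3-dimethyl-10-lavandulyl-6-phenyl-2,3,6,7-tetrahydro-4H,8H-pyrano[3,2-g]chromene-4,8-dione (chromanone closed from the C6 oxygen; C3′ epimers, cis-rich)
Conditions: quinine (0.3 equiv), PhCl, 15 °C
Reagents that add atoms: none
Why: Quinine-catalysed asymmetric intramolecular oxa-Michael addition of the C6 phenol to the tigloyl enone: the alkaloid controls the face of the β-carbon and sets C2′ (R), while C3′ arises by protonation and is corrected in step 12.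

Step 12
Reactants: 27 (2R,6S)-5-ethoxy-2,3-dimethyl-10-lavandulyl-6-phenyl-2,3,6,7-tetrahydro-4H,8H-pyrano[3,2-g]chromene-4,8-dione
Product: 28 methyl (3S)-3-[(2R,3R)-5-ethoxy-7-hydroxy-2,3-dimethyl-8-lavandulyl-4-oxo-3,4-dihydro-2H-chromen-6-yl]-3-phenylpropanoate
Conditions: Et3N, MeOH, 40 °C
Reagents that add atoms: methanol CO
Why: Amine-catalysed methanolysis of the activated aryl lactone should free the C2 phenol and restore the methyl ester, while the same base equilibrates C3′ by enolisation to the diequatorial trans-2,3-dimethyl arrangement (thermodynamic control, C2′ untouched).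

Step 13
Reactants: 28 methyl (3S)-3-[(2R,3R)-5-ethoxy-7-hydroxy-2,3-dimethyl-8-lavandulyl-4-oxo-3,4-dihydro-2H-chromen-6-yl]-3-phenylpropanoate; 29 (2R)-but-3-en-2-ol
Product: 30 methyl (3S)-3-[(2R,3R)-7-{[(2S)-but-3-en-2-yl]oxy}-5-ethoxy-2,3-dimethyl-8-lavandulyl-4-oxo-3,4-dihydro-2H-chromen-6-yl]-3-phenylpropanoate
Conditions: PPh3, DIAD (i-PrO2C–N=N–CO2i-Pr), toluene, 0 → 23 °C
Reagents that add atoms: none
Why: Mitsunobu etherification of the acidic C2 phenol (the only free OH) with the secondary allylic alcohol should proceed by SN2 with inversion, turning (R)-29 into the (S)-configured aryl 1-methylallyl ether.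

Step 14
Reactants: 30 methyl (3S)-3-[(2R,3R)-7-{[(2S)-but-3-en-2-yl]oxy}-5-ethoxy-2,3-dimethyl-8-lavandulyl-4-oxo-3,4-dihydro-2H-chromen-6-yl]-3-phenylpropanoate
Product: 31 methyl (3S)-3-[(2R,3R,8S)-8-[(2E)-but-2-en-1-yl]-5-ethoxy-2,3-dimethyl-8-lavandulyl-4,7-dioxo-3,4,7,8-tetrahydro-2H-chromen-6-yl]-3-phenylpropanoate
Conditions: toluene, 110 °C (sealed tube)
Reagents that add atoms: none
Why: Dearomative aromatic Claisen rearrangement ([3,3]) to the ortho carbon C1 through a chair transition state with the methyl group pseudo-equatorial should transfer the chirality of the (S)-ether carbon to C1 (S) and give the (E)-butenyl group; C5 (para) is blocked by the acyl group and the α-branched substituent on C3 disfavours migration there.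

Step 15
Reactants: 31 methyl (3S)-3-[(2R,3R,8S)-8-[(2E)-but-2-en-1-yl]-5-ethoxy-2,3-dimethyl-8-lavandulyl-4,7-dioxo-3,4,7,8-tetrahydro-2H-chromen-6-yl]-3-phenylpropanoate; 32 2-methylbut-2-ene
Product: 33 methyl (3S)-3-[(2R,3R,8S)-5-ethoxy-2,3-dimethyl-8-(3-methylbut-2-en-1-yl)-8-lavandulyl-4,7-dioxo-3,4,7,8-tetrahydro-2H-chromen-6-yl]-3-phenylpropanoate
Conditions: second-generation Hoveyda–Grubbs catalyst RuCl2(H2IMes)(=CH–C6H4-2-Oi-Pr) (5 mol %), 32 as solvent, 40 °C
Reagents that add atoms: none
Why: Olefin cross-metathesis of the 1,2-disubstituted butenyl group with 2-methylbut-2-ene as solvent should exchange the ethylidene terminus for isopropylidene (butenyl to prenyl), the trisubstituted and the branched 1,1-disubstituted alkenes being much slower partners.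

Step 16
Reactants: 33 methyl (3S)-3-[(2R,3R,8S)-5-ethoxy-2,3-dimethyl-8-(3-methylbut-2-en-1-yl)-8-lavandulyl-4,7-dioxo-3,4,7,8-tetrahydro-2H-chromen-6-yl]-3-phenylpropanoate
Product: 35 (3S)-3-[(2R,3R,8S)-5-hydroxy-2,3-dimethyl-8-(3-methylbut-2-en-1-yl)-8-lavandulyl-4,7-dioxo-3,4,7,8-tetrahydro-2H-chromen-6-yl]-3-phenylpropanoic acid (target), via enol methyl ester 34 (not isolated)
Conditions: 1 M HCl, THF, 23 °C; then LiOH, THF/H2O, 0 → 23 °C; 1 M HCl work-up
Reagents that add atoms: water O; lithium hydroxide [Li+].[OH-]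
Why: Acid hydrolysis of the vinylogous ethyl ester (addition–elimination at C4) followed by saponification of the methyl ester on the C4 enolate, whose charge should protect the pyranone from E1cB ring opening; no stereocentre is touched.

**Compound list**

1 | (4S)-4-benzyl-1,3-oxazolidin-2-one | O=C1N[C@@H](Cc2ccccc2)CO1 | starting material
2 | 3-methylbut-2-enoyl chloride | CC(C)=CC(Cl)=O | starting material
3 | (4S)-4-benzyl-3-(3-methylbut-2-enoyl)-1,3-oxazolidin-2-one | CC(C)=CC(=O)N1[C@@H](Cc2ccccc2)COC1=O | intermediate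
4 | 1-bromo-3-methylbut-2-ene (prenyl bromide) | CC(C)=CCBr | starting material
5 | (4S)-4-benzyl-3-[(2S)-5-methyl-2-(prop-1-en-2-yl)hex-4-enoyl]-1,3-oxazolidin-2-one | C=C(C)[C@H](CC=C(C)C)C(=O)N1[C@@H](Cc2ccccc2)COC1=O | intermediate
6 | (2S)-5-methyl-2-(prop-1-en-2-yl)hex-4-en-1-ol ((S)-lavandulol) | C=C(C)[C@H](CC=C(C)C)CO | intermediate
7 | ethyne | C#C | starting material
8 | (2S)-5-methyl-2-(prop-1-en-2-yl)hex-4-en-1-yl trifluoromethanesulfonate | C=C(C)[C@H](CC=C(C)C)COS(=O)(=O)C(F)(F)F | intermediate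
9 | (4R)-7-methyl-4-(prop-1-en-2-yl)oct-6-en-1-yne | C=C(C)[C@H](CC=C(C)C)CC#C | intermediate
10 | lithium (4R)-7-methyl-4-(prop-1-en-2-yl)oct-6-en-1-yn-1-olate | C=C(C)[C@H](CC=C(C)C)CC#CO[Li] | intermediate
11 | {[(4R)-7-methyl-4-(prop-1-en-2-yl)oct-6-en-1-yn-1-yl]oxy}tri(propan-2-yl)silane | C=C(C)[C@H](CC=C(C)C)CC#CO[Si](C(C)C)(C(C)C)C(C)C | intermediate
12 | 4-phenyloxane-2,6-dione (3-phenylglutaric anhydride) | O=C1CC(c2ccccc2)CC(=O)O1 | starting material
13 | (3S)-5-methoxy-5-oxo-3-phenylpentanoic acid | OC(=O)C[C@@H](CC(=O)OC)c1ccccc1 | intermediate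
14 | methyl (3R)-5-chloro-5-oxo-3-phenylpentanoate | ClC(=O)C[C@@H](CC(=O)OC)c1ccccc1 | intermediate
15 | ethoxyethyne | CCOC#C | starting material
16 | methyl (3R)-5-oxo-3-phenylpent-4-enoate (aldoketene) | O=C=C[C@@H](CC(=O)OC)c1ccccc1 | intermediate
17 | methyl (3R)-3-(2-ethoxy-4-oxocyclobut-2-en-1-yl)-3-phenylpropanoate (both epimers at the ring CH) | CCOC1=CC(=O)C1[C@@H](CC(=O)OC)c2ccccc2 | intermediate
18 | methyl (3R,4Z)-5-ethoxy-7-oxo-3-phenylhepta-4,6-dienoate (vinylketene) | O=C=C/C(OCC)=C/[C@@H](CC(=O)OC)c1ccccc1 | intermediate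
19 | 4-[(1Z,3R)-1-ethoxy-5-methoxy-5-oxo-3-phenylpent-1-en-1-yl]-2-lavandulyl-3-[tri(propan-2-yl)silyloxy]cyclobut-2-en-1-one (both epimers at C4) | C=C(C)[C@H](CC=C(C)C)CC1=C(O[Si](C(C)C)(C(C)C)C(C)C)C(/C(OCC)=C/[C@@H](CC(=O)OC)c2ccccc2)C1=O | intermediate
20 | methyl (3R,4Z,6E)-5-ethoxy-8-lavandulyl-9-oxo-3-phenyl-7-[tri(propan-2-yl)silyloxy]nona-4,6,8-trienoate (dienylketene) | C=C(C)[C@H](CC=C(C)C)CC(=C=O)/C(O[Si](C(C)C)(C(C)C)C(C)C)=C\C(OCC)=C\[C@@H](CC(=O)OC)c1ccccc1 | intermediate
21 | methyl (3R)-3-{2-ethoxy-5-lavandulyl-6-oxo-4-[tri(propan-2-yl)silyloxy]cyclohexa-2,4-dien-1-yl}-3-phenylpropanoate (both epimers at the ring CH) | C=C(C)[C@H](CC=C(C)C)CC1=C(O[Si](C(C)C)(C(C)C)C(C)C)C=C(OCC)C([C@@H](CC(=O)OC)c2ccccc2)C1=O | intermediate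
22 | methyl (3S)-3-{6-ethoxy-2-hydroxy-3-lavandulyl-4-[tri(propan-2-yl)silyloxy]phenyl}-3-phenylpropanoate | C=C(C)[C@H](CC=C(C)C)Cc1c(O)c([C@@H](CC(=O)OC)c2ccccc2)c(OCC)cc1O[Si](C(C)C)(C(C)C)C(C)C | intermediate
23 | methyl (3S)-3-(6-ethoxy-2,4-dihydroxy-3-lavandulylphenyl)-3-phenylpropanoate | C=C(C)[C@H](CC=C(C)C)Cc1c(O)c([C@@H](CC(=O)OC)c2ccccc2)c(OCC)cc1O | intermediate
24 | (4S)-5-ethoxy-7-hydroxy-8-lavandulyl-4-phenyl-3,4-dihydro-2H-chromen-2-one | C=C(C)[C@H](CC=C(C)C)Cc1c2OC(=O)C[C@@H](c3ccccc3)c2c(OCC)cc1O | intermediate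
25 | (2E)-2-methylbut-2-enoyl chloride (tigloyl chloride) | C/C=C(\C)C(Cl)=O | starting material
26 | (4S)-5-ethoxy-7-hydroxy-6-[(2E)-2-methylbut-2-enoyl]-8-lavandulyl-4-phenyl-3,4-dihydro-2H-chromen-2-one | C=C(C)[C@H](CC=C(C)C)Cc1c2OC(=O)C[C@@H](c3ccccc3)c2c(OCC)c(C(=O)/C(C)=C/C)c1O | intermediate
27 | (2R,6S)-5-ethoxy-2,3-dimethyl-10-lavandulyl-6-phenyl-2,3,6,7-tetrahydro-4H,8H-pyrano[3,2-g]chromene-4,8-dione (C3′ epimers) | C=C(C)[C@H](CC=C(C)C)Cc1c2OC(=O)C[C@@H](c3ccccc3)c2c(OCC)c4c1O[C@H](C)C(C)C4=O | intermediate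
28 | methyl (3S)-3-[(2R,3R)-5-ethoxy-7-hydroxy-2,3-dimethyl-8-lavandulyl-4-oxo-3,4-dihydro-2H-chromen-6-yl]-3-phenylpropanoate | C=C(C)[C@H](CC=C(C)C)Cc1c(O)c([C@@H](CC(=O)OC)c2ccccc2)c(OCC)c3c1O[C@H](C)[C@@H](C)C3=O | intermediate
29 | (2R)-but-3-en-2-ol | C[C@@H](O)C=C | starting material
30 | methyl (3S)-3-[(2R,3R)-7-{[(2S)-but-3-en-2-yl]oxy}-5-ethoxy-2,3-dimethyl-8-lavandulyl-4-oxo-3,4-dihydro-2H-chromen-6-yl]-3-phenylpropanoate | C=C(C)[C@H](CC=C(C)C)Cc1c(O[C@@H](C)C=C)c([C@@H](CC(=O)OC)c2ccccc2)c(OCC)c3c1O[C@H](C)[C@@H](C)C3=O | intermediate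
31 | methyl (3S)-3-[(2R,3R,8S)-8-[(2E)-but-2-en-1-yl]-5-ethoxy-2,3-dimethyl-8-lavandulyl-4,7-dioxo-3,4,7,8-tetrahydro-2H-chromen-6-yl]-3-phenylpropanoate | C=C(C)[C@H](CC=C(C)C)C[C@]1(C/C=C/C)C(=O)C([C@@H](CC(=O)OC)c2ccccc2)=C(OCC)C2=C1O[C@H](C)[C@@H](C)C2=O | intermediate
32 | 2-methylbut-2-ene | CC=C(C)C | starting material
33 | methyl (3S)-3-[(2R,3R,8S)-5-ethoxy-2,3-dimethyl-8-(3-methylbut-2-en-1-yl)-8-lavandulyl-4,7-dioxo-3,4,7,8-tetrahydro-2H-chromen-6-yl]-3-phenylpropanoate | C=C(C)[C@H](CC=C(C)C)C[C@]1(CC=C(C)C)C(=O)C([C@@H](CC(=O)OC)c2ccccc2)=C(OCC)C2=C1O[C@H](C)[C@@H](C)C2=O | intermediate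
34 | methyl (3S)-3-[(2R,3R,8S)-5-hydroxy-2,3-dimethyl-8-(3-methylbut-2-en-1-yl)-8-lavandulyl-4,7-dioxo-3,4,7,8-tetrahydro-2H-chromen-6-yl]-3-phenylpropanoate | C=C(C)[C@H](CC=C(C)C)C[C@]1(CC=C(C)C)C(=O)C([C@@H](CC(=O)OC)c2ccccc2)=C(O)C2=C1O[C@H](C)[C@@H](C)C2=O | intermediate
35 | (3S)-3-[(2R,3R,8S)-5-hydroxy-2,3-dimethyl-8-(3-methylbut-2-en-1-yl)-8-[(2R)-5-methyl-2-(prop-1-en-2-yl)hex-4-en-1-yl]-4,7-dioxo-3,4,7,8-tetrahydro-2H-chromen-6-yl]-3-phenylpropanoic acid | C=C(C)[C@H](CC=C(C)C)C[C@]1(CC=C(C)C)C(=O)C([C@@H](CC(=O)O)c2ccccc2)=C(O)C2=C1O[C@H](C)[C@@H](C)C2=O | target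

**Count.** Total steps: 16. Longest linear sequence: 13 steps (steps 1–5 and 9–16).

**Steps most likely to fail**

Step 14 (dearomative Claisen rearrangement). The [3,3] shift may go to the other ortho carbon (C3) instead of C1, or pass through boat or axial-methyl transition states, which would erode regio- and stereocontrol at C1. The fallback abandons the sigmatropic approach and sets out from phenol 28. Alkylative dearomatisation with prenyl bromide 4 under chiral phase-transfer catalysis (N-(9-anthracenylmethyl)cinchonidinium bromide or its cinchoninium pseudo-enantiomer, 50% aq. KOH, toluene, −20 °C) should C-alkylate the C2 phenoxide at C1. The catalyst is chosen for the 8S configuration and any C1 epimer is removed by chromatography. This comes back to the route at 33 and bypasses 30, 31 and the metathesis.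

Step 15 (cross-metathesis). Ring-closing metathesis of the substrate-bound ruthenium alkylidene onto the isopropenyl group (spiro-cyclohexene) or onto the prenyl alkene of the lavandulyl group may compete with cross-metathesis. The fallback avoids metathesis and sets out from phenol 28. O-alkylation catalysed by Pd(PPh3)4 with methyl 2-methylbut-3-en-2-yl carbonate (THF, 0 °C) should give the 1,1-dimethylallyl ether methyl (3S)-3-[(2R,3R)-5-ethoxy-2,3-dimethyl-7-[(2-methylbut-3-en-2-yl)oxy]-8-lavandulyl-4-oxo-3,4-dihydro-2H-chromen-6-yl]-3-phenylpropanoate F1. Heating it (toluene, 100 °C) should effect the dearomative Claisen rearrangement, which places a prenyl group directly on C1 and comes back to the route at 33. In this variant C1 is controlled only by the substrate, so the C1 epimers would be separated by chromatography.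

Step 13 (Mitsunobu etherification). The doubly ortho-substituted phenol may react sluggishly, and the activated allylic alcohol may be attacked in the SN2′ sense (linear butenyl ether) or eliminate. The fallback replaces SN2 inversion by catalyst-controlled allylic substitution and sets out from 28. Its sodium phenoxide (NaH, THF) is treated with (E)-but-2-en-1-yl methyl carbonate, [Ir(cod)Cl]2 and a chiral phosphoramidite ligand (enantiomer chosen for the S ether). This should give the branched ether and come back to the route at 30.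

**Further compounds**

F0 | step 14 | none | none
F1 | step 15 | methyl (3S)-3-[(2R,3R)-5-ethoxy-2,3-dimethyl-7-[(2-methylbut-3-en-2-yl)oxy]-8-lavandulyl-4-oxo-3,4-dihydro-2H-chromen-6-yl]-3-phenylpropanoate | C=C(C)[C@H](CC=C(C)C)Cc1c(OC(C)(C)C=C)c([C@@H](CC(=O)OC)c2ccccc2)c(OCC)c3c1O[C@H](C)[C@@H](C)C3=O
F0 | step 13 | none | none
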